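The rate constants were drawn at random within sensible limits; the flask was simulated.

I decide to follow these flasks by counting turnovers, since the catalyst charge is the one thing that differs between them.

- south-east: substrate 1.0 M; partner 0.950 M; free catalyst 2.0 mM; time 25 min
- north-west: substrate 1.0 M; partner 0.950 M; free catalyst 4.0 mM; time 25 min

    substrate + free catalyst ⇌ catalyst intermediate A (K1 = 1.4 M⁻¹, k1 = 235 M⁻¹ min⁻¹)
    partner + catalyst intermediate A → catalyst intermediate B (k2 = 184 M⁻¹ min⁻¹)
    catalyst intermediate B ⇌ by-product + catalyst intermediate C (K3 = 0.683 M, k3 = 60.5 min⁻¹)
    catalyst intermediate C → free catalyst + target (k4 = 241 min⁻¹)
    target + free catalyst ⇌ isomer of the product + free catalyst, rate k5*[free catalyst]*[target] forward; the back reaction follows from the equilibrium constant (K5 = 1.7, k5 = 44.3 M⁻¹ min⁻¹)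

- which of the two there is more of at the end, south-east (target / isomer of the product)
- which of the two there is more of at the end, north-west (target / isomer of the product)
- final target, as a percentage of the substrate charged, in south-east
- final target, as a percentage of the substrate charged, in north-west

I add up the waits of one turn of the cycle at the start, with substrate and partner as charged and the way back from by-product left out. That gives a turnover frequency of 28.8 min⁻¹. South-east then gets 1.44 and north-west 2.88: this is what I carry, the turnover count, the number of substrate charges the catalyst passes in the time at its starting rate.

But the rate does not stay. Substrate and partner fall together, partner being the limiting reagent, so at 50.0 % conversion the rate is down by a factor of 1.68, and at 75.0 % by a factor of 4.10. Summed along the way, these slowings make 75.0 % cost a count of 1.24, and 90.0 % a count of 2.71. So I reckon south-east, whose count is larger than the first cost, to end a little past 75.0 %, and north-west, whose count is larger than the second, a little past 90.0 %.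

The isomerisation needs free catalyst, and at the start that is 24.0 % of the charge. At that starting share I reckon a relaxation half-life of target and isomer of the product of 20.5 min in south-east and 10.3 min in north-west, which is shorter. I commit to target ahead in south-east and isomer of the product ahead in north-west.

The forecast gives target ahead in south-east with 46.5 % target, and isomer of the product ahead in north-west with 37 % target, saying that “isomerisation lags” at the lower charge.

South-east ends with target in front, 46.2 % against 31.8 %, and the two together make 78.1 %. North-west ends with isomer of the product in front, 54.1 % against 36.2 %, and the two together make 90.3 %.

North-west reaches the count of 1.44 at 12.5 min, and there it holds 46.2 % target and 31.8 % isomer of the product, what south-east holds at its end, while at a count of 1.73, read at 15 min, north-west holds 43.2 % against 39.3 %. At the end of north-west the relaxation half-life of target and isomer of the product, by that step alone and both ways together, is 2.85 min, short against the 25 min of the run, and isomer of the product per target stands at 1.50 against an equilibrium constant of 1.7.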